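## Retrosynthetic overview

1. 20 ⇐ 17 by turning the prenyl end into (E)-CH=CH–CMe2OH (hydroxyselenation, selenoxide elimination); 17 ⇐ 15 + senecioic acid 16 by Mitsunobu inversion at C8.
2. Oxirane (second ring): Sharpless epoxidation of the E-Δ6 olefin of the finished carbocycle 14 – cyclase first, epoxidase second, as in the presumed biogenesis.
3. 11-Membered carbocycle (first ring): the cyclase bond C1–C11 by cation–olefin macrocyclisation. The tertiary C11 cation is a Co2(CO)6-stabilised propargylic cation (complexed alkyne = masked Z-Δ9); the olefin is the C1 end of a silyl dienol ether (masked C17 enal). Both C11 epimers of the precursor converge on one cation.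
4. Open C20 chain ⇐ two C10 terpenes: β-myrcene (C1–C8, C17, C18) and racemic dehydrolinalool (C9–C16, C19, C20), joined at C8–C9 by catalytic asymmetric alkynylation.

Assumption: technical β-myrcene and racemic dehydrolinalool count as cheap commercial materials. Locants are those of the geranylgeranyl chain (ring = C1–C11, C17 = carbon on C3, C18 = Me on C7, C19 = Me on C11, side chain = C12–C16 and C20).

Descriptor note: the arrangement in space at C8 is the same from 6 to 15. Its label is R while C9 is alkynyl or cobalt-bound (6–12) and S once C9 is alkenyl (13–15); step 11 inverts it to R (17–20). The oxirane carbon C7 is labelled S in the free alcohol 15 and R in the esters 17–20 without any change in space.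

## Route

Step 1
Reactants: 1 β-myrcene
Product: 3 (2E)-2-methyl-6-methylideneocta-2,7-dienal, via allylic alcohol 2 (not isolated)
Conditions: SeO2 (0.3 equiv), t-BuOOH (3 equiv), salicylic acid (0.1 equiv), CH2Cl2, 25 °C; aqueous wash; then MnO2 (10 equiv), CH2Cl2, 25 °C
Reagents that add atoms: tert-butyl hydroperoxide CC(C)(C)OO; selenium dioxide O=[Se]=O (catalytic O carrier)
Why: SeO2/t-BuOOH allylic oxidation (ene reaction, then [2,3]-shift) attacks the E-methyl of the trisubstituted olefin, and MnO2 converges alcohol and aldehyde on the E-enal, which also deactivates Δ6 for step 2.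

Step 2
Reactants: 3 (2E)-2-methyl-6-methylideneocta-2,7-dienal
Product: 4 (2E)-5-(2-ethenyloxiran-2-yl)-2-methylpent-2-enal
Conditions: mCPBA (1.05 equiv), NaHCO3, CH2Cl2, 0 °C
Reagents that add atoms: mCPBA OOC(=O)c1cccc(Cl)c1
Why: Prilezhaev epoxidation takes the most electron-rich C=C left, the 1,1-disubstituted C3=C17 bond of the diene (the enal C=C is deactivated); the racemic oxirane centre is removed again in step 5.

Step 3
Reactants: 4 (2E)-5-(2-ethenyloxiran-2-yl)-2-methylpent-2-enal; 5 (±)-dehydrolinalool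
Product: 6 (8R)-propargylic diol
Conditions: (S,S)-ProPhenol (20 mol%), Ph3P=O (40 mol%), Me2Zn (4 equiv), 5 (3 equiv), toluene, 4 °C; NH4Cl work-up
Reagents that add atoms: none
Why: Trost ProPhenol–zinc asymmetric alkynylation of an α-branched enal adds the zinc acetylide of 5 (tertiary OH carried as its zinc alkoxide) to the Si face of C8=O and sets C8; the ligand enantiomer is the one for Si-face delivery (the antipode gives 8-epi-6), and C3 and C11 stay as irrelevant mixtures.

Step 4
Reactants: 6 (8R)-propargylic diol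
Product: 7 8-O-TBS ether of 6
Conditions: TBSCl (1.3 equiv), imidazole (2.5 equiv), DMF, 0 → 25 °C
Reagents that add atoms: tert-butyldimethylsilyl chloride CC(C)(C)[Si](C)(C)Cl
Why: silyl ether formation at the secondary alcohol only (the tertiary propargylic OH is too hindered); the TBS ether is meant to resist ionisation at C8 in step 7.

Step 5
Reactants: 7 8-O-TBS ether of 6
Product: 8 (2E,6E,8R)-C17 enal
Conditions: Pd(PPh3)4 (5 mol%), THF, 25 → 50 °C
Reagents that add atoms: none
Why: Pd(0)-catalysed vinyloxirane-to-enal isomerisation (π-allylpalladium alkoxide, net hydride shift from C17 to C1) gives the thermodynamic E-enal; the alkyne, the silyl ether and the free tertiary alcohol carry no leaving group for Pd(0).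

Step 6
Reactants: 8 (2E,6E,8R)-C17 enal
Product: 9 bis-trimethylsilyl compound (17-O-TMS dienol ether, 11-O-TMS)
Conditions: TMSOTf (2.5 equiv), Et3N (4 equiv), Et2O, 0 °C; filtered through Celite, used crude
Reagents that add atoms: trimethylsilyl triflate C[Si](C)(C)OS(=O)(=O)C(F)(F)F
Why: soft γ-enolisation of the enal gives the 1-silyloxy-1,3-diene (nucleophilic at C1), and the tertiary OH is silylated to the group that will ionise; the secondary OTBS is untouched.

Step 7
Reactants: 9 bis-trimethylsilyl compound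
Product: 12 macrocyclic (8R,11S) hexacarbonyldicobalt enal complex, via cobalt alkyne complex 10 (not isolated), via propargylic cation 11 (not isolated)
Conditions: Co2(CO)8 (1.1 equiv), CH2Cl2, 25 °C, 1 h; dilute to 1 mM, BF3·OEt2 (1.5 equiv, promoter, not consumed), −78 → −30 °C; Et3N quench
Reagents that add atoms: dicobalt octacarbonyl O=C=[Co](=C=O)(=C=O)(=C=O)[Co](=C=O)(=C=O)(=C=O)=C=O
Why: Proposed new method: Co2(CO)8 complexes the only alkyne and bends C8–C9–C10–C11 to about 140° (a masked Z-olefin); BF3 ionises the tertiary propargylic OSiMe3 of both C11 epimers to one fluxional Nicholas cation, which is captured at C11 by the γ-terminus C1 of the silyl dienol ether (vinylogous Mukaiyama-type alkylation; α-attack would need a 9-ring with two adjacent quaternary carbons and the allene pathway is blocked by cobalt) to close the cyclase bond C1–C11 and release the E-enal; C11 is set under control of C8 in a model where H-8 eclipses the complexed C9–C10 bond, C7 and the incoming C1 stay on the same face, and the larger homoprenyl group sits outward on the cation with methyl inside, giving (8R,11S); closest known chemistry is the Lewis-acid-mediated intramolecular Nicholas reaction of silyl enol ethers and allylsilanes to 6–8-membered cobalt-complexed cycloalkynes and γ-selective alkylation of 1-silyloxydienes by carbenium ions.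

Step 8
Reactants: 12 macrocyclic (8R,11S) hexacarbonyldicobalt enal complex
Product: 13 (2E,6E,9Z,8S,11S)-macrocyclic trienal TBS ether
Conditions: n-Bu3SnH (6 equiv), benzene, 65 °C
Reagents that add atoms: none
Why: reductive decomplexation of an endocyclic (alkyne)Co2(CO)6 complex with tin hydride delivers two hydrogens syn and gives the cis (Z) C9=C10 olefin directly.

Step 9
Reactants: 13 (2E,6E,9Z,8S,11S)-macrocyclic trienal TBS ether
Product: 14 (8S,11S)-macrocyclic dienol
Conditions: TBAF (1.5 equiv), AcOH (1.5 equiv), THF, 0 → 25 °C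
Reagents that add atoms: none
Why: fluoride desilylation, buffered with acetic acid so that the enal is not enolised.

Step 10
Reactants: 14 (8S,11S)-macrocyclic dienol
Product: 15 (6S,7S,8S,11S)-erythro epoxy alcohol
Conditions: Ti(OiPr)4 (0.3 equiv), L-(+)-DIPT (0.36 equiv), t-BuOOH (2 equiv, decane), 4 Å MS, CH2Cl2, −20 °C
Reagents that add atoms: tert-butyl hydroperoxide CC(C)(C)OO
Why: Sharpless asymmetric epoxidation of the E-trisubstituted allylic alcohol, with L-(+)-tartrate matched to the (8S) carbinol, gives the erythro 6,7-oxirane with the C6/C7 arrangement of the target and removes material of the wrong C8 series by kinetic resolution; the Z-Δ9 allylic olefin (quaternary cis substituent), the enal and Δ14 are not epoxidised.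

Step 11
Reactants: 15 (6S,7S,8S,11S)-erythro epoxy alcohol; 16 senecioic acid (3-methylbut-2-enoic acid)
Product: 17 (6S,7R,8R,11S)-threo epoxy senecioate
Conditions: PPh3 (3 equiv), DIAD (3 equiv), toluene, 0 → 25 °C
Reagents that add atoms: none
Why: Mitsunobu esterification proceeds by SN2 inversion at C8, which turns the erythro alcohol into the threo ester of the target and installs the senecioate in one operation; SN2′ is blocked by the quaternary C11.

Step 12
Reactants: 17 (6S,7R,8R,11S)-threo epoxy senecioate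
Product: 20 target CNP0164725.3, via hydroxy selenide 18 (not isolated), via selenoxide 19 (not isolated)
Conditions: N-(phenylseleno)phthalimide (1.2 equiv), H2O (10 equiv), PPTS (10 mol%), CH2Cl2–MeCN, 0 °C; then NaIO4, NaHCO3, THF–H2O, 25 °C
Reagents that add atoms: water O; N-(phenylseleno)phthalimide O=C1c2ccccc2C(=O)N1[Se]c1ccccc1 (supplies the PhSe group of 18 and 19 only)
Why: Markovnikov hydroxyselenation of the only electron-rich olefin (Δ14) puts OH on C15 and PhSe on C14, and selenoxide syn-elimination can only go toward C13, giving the (E)-allylic tertiary alcohol.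

## Compound list

Cobalt complexes are written as C2Co2 tetrahedranes with Co=C=O carbonyls. Centres that are mixtures (C3 in 4, 6, 7; C11 in 5–10; C14 in 18, 19; dienol ether geometry in 9–11) carry no stereo mark.

1 | β-myrcene (7-methyl-3-methylideneocta-1,6-diene) | C=CC(=C)CCC=C(C)C | starting material
2 | (2E)-2-methyl-6-methylideneocta-2,7-dien-1-ol | OC/C(C)=C/CCC(=C)C=C | intermediate (not isolated)
3 | (2E)-2-methyl-6-methylideneocta-2,7-dienal | O=C/C(C)=C/CCC(=C)C=C | intermediate
4 | (2E)-5-(2-ethenyloxiran-2-yl)-2-methylpent-2-enal, racemic | O=C/C(C)=C/CCC1(CO1)C=C | intermediate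
5 | (±)-dehydrolinalool (3,7-dimethyloct-6-en-1-yn-3-ol) | C#CC(C)(O)CCC=C(C)C | starting material
6 | (3E,5R)-1-(2-ethenyloxiran-2-yl)-4,8,12-trimethyltrideca-3,11-dien-6-yne-5,8-diol (8R in chain locants) | C=CC1(CO1)CC/C=C(\C)[C@@H](O)C#CC(C)(O)CCC=C(C)C | intermediate
7 | 8-O-tert-butyldimethylsilyl ether of 6 | C=CC1(CO1)CC/C=C(\C)[C@@H](O[Si](C)(C)C(C)(C)C)C#CC(C)(O)CCC=C(C)C | intermediate
8 | (2E,6E,8R)-enal OHC(C17)–C3(=C2H–C1H3)–C4H2–C5H2–C6H=C7(Me)–C8H(OTBS)–C9≡C10–C11(Me)(OH)–CH2CH2CH=CMe2 | C/C=C(/C=O)CC/C=C(\C)[C@@H](O[Si](C)(C)C(C)(C)C)C#CC(C)(O)CCC=C(C)C | intermediate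
9 | 17-O-trimethylsilyl dienol ether (C1H2=C2H–C3=C17H–OTMS) and 11-O-trimethylsilyl ether of 8 | C=CC(=CO[Si](C)(C)C)CC/C=C(\C)[C@@H](O[Si](C)(C)C(C)(C)C)C#CC(C)(O[Si](C)(C)C)CCC=C(C)C | intermediate
10 | μ-(C9,C10-alkyne)hexacarbonyldicobalt complex of 9 | C=CC(=CO[Si](C)(C)C)CC/C=C(\C)[C@@H](O[Si](C)(C)C(C)(C)C)C12C3(C(C)(O[Si](C)(C)C)CCC=C(C)C)[Co]1(=C=O)(=C=O)(=C=O)[Co]23(=C=O)(=C=O)=C=O | intermediate (not isolated)
11 | C11 propargylic cation of 10, trimethylsiloxytrifluoroborate ion pair | C=CC(=CO[Si](C)(C)C)CC/C=C(\C)[C@@H](O[Si](C)(C)C(C)(C)C)C12C3([C+](C)CCC=C(C)C)[Co]1(=C=O)(=C=O)(=C=O)[Co]23(=C=O)(=C=O)=C=O.C[Si](C)(C)O[B-](F)(F)F | intermediate (not isolated)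
12 | (2E,6E,8R,11S)-8-(TBS-oxy)-11-methyl-11-(4-methylpent-3-enyl)-3-formyl-7-methylcycloundeca-2,6-dien-9-yne, Co2(CO)6 complex | CC(C)(C)[Si](C)(C)O[C@H]1C23C4([C@@](C)(CCC=C(C)C)C/C=C(/C=O)CC/C=C1\C)[Co]2(=C=O)(=C=O)(=C=O)[Co]34(=C=O)(=C=O)=C=O | intermediate
13 | (2E,6E,9Z,8S,11S)-macrocyclic trienal, 8-OTBS | CC(C)(C)[Si](C)(C)O[C@H]1/C=C\[C@@](C)(CCC=C(C)C)C/C=C(/C=O)CC/C=C1\C | intermediate
14 | (2E,6E,9Z,8S,11S)-macrocyclic trienal, 8-OH | O[C@H]1/C=C\[C@@](C)(CCC=C(C)C)C/C=C(/C=O)CC/C=C1\C | intermediate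
15 | (6S,7S,8S,11S)-6,7-epoxy-8-hydroxy macrocyclic dienal (erythro) | O[C@H]1/C=C\[C@@](C)(CCC=C(C)C)C/C=C(/C=O)CC[C@@H]2O[C@]21C | intermediate
16 | senecioic acid (3-methylbut-2-enoic acid) | CC(C)=CC(=O)O | starting material
17 | (6S,7R,8R,11S)-6,7-epoxy-8-senecioyloxy macrocyclic dienal with 4-methylpent-3-enyl side chain (threo) | CC(C)=CC(=O)O[C@@H]1/C=C\[C@@](C)(CCC=C(C)C)C/C=C(/C=O)CC[C@@H]2O[C@]21C | intermediate
18 | 15-hydroxy-14-phenylselanyl adduct of 17 | CC(C)=CC(=O)O[C@@H]1/C=C\[C@@](C)(CCC([Se]c3ccccc3)C(C)(C)O)C/C=C(/C=O)CC[C@@H]2O[C@]21C | intermediate (not isolated)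
19 | selenoxide of 18 | CC(C)=CC(=O)O[C@@H]1/C=C\[C@@](C)(CCC([Se](=O)c3ccccc3)C(C)(C)O)C/C=C(/C=O)CC[C@@H]2O[C@]21C | intermediate (not isolated)
20 | CNP0164725.3 | CC(C)=CC(=O)O[C@@H]1/C=C\[C@@](C)(C/C=C/C(C)(C)O)C/C=C(/C=O)CC[C@@H]2O[C@]21C | target

## Step count and risks

Total step count: 12. Longest linear sequence: 12 steps (1 → 20); 5 and 16 are bought.

The three steps most likely to fail:

Step 7, the 11-membered Nicholas closure. Cation 11 may eliminate to the enyne, the bis-allylic/propargylic C8–OTBS may ionise in competition, or the C11 ratio may be poor (the facial model is untested). The fallback puts the oxirane and the ester on the open chain first, so that C8 is α to an oxirane and cannot ionise, three contiguous stereocentres and a rigid trans-oxirane bias the closure, and no substitution on the macrocycle is needed. It sets out from 6. Sharpless epoxidation (Ti(OiPr)4, L-(+)-DIPT, t-BuOOH; matched) gives the acyclic erythro epoxy diol F1. Mitsunobu esterification with 16 inverts C8 to the threo senecioate F2. Pd(PPh3)4 isomerises the vinyloxirane to the enal F3, and TMSOTf/Et3N gives the bis-trimethylsilyl compound F4. Co2(CO)8 forms the cobalt complex F5 (not isolated); catalytic TMSOTf at −78 °C ionises it to the propargylic cation F6 (not isolated), which closes to the macrocyclic cobalt complex F7. Bu3SnH as in step 8 then gives 17, where the route is rejoined.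

Step 11, SN2 inversion at a ring carbon next to a fully substituted oxirane carbon. The backside of C8 may be shielded by the ring, and senecioic acid is a weak Mitsunobu acid. The fallback replaces oxyphosphonium activation by ionic displacement of a preformed sulfonate. It sets out from 15: chloromethanesulfonyl chloride and pyridine give the 8-O-chloromethanesulfonate F8, and caesium 3-methylbut-2-enoate (from 16 and Cs2CO3) with 18-crown-6 in toluene displaces it with inversion to return to 17.

Step 8, reductive decomplexation in the presence of the enal. Tin hydride or cobalt hydride species may reduce the conjugated aldehyde. The fallback separates metal removal from reduction. It sets out from 12: ceric ammonium nitrate in acetone at −40 °C frees the cyclic enyne F9, and Lindlar semihydrogenation (H2, Pd/CaCO3–Pb, quinoline) gives 13.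

## Further compounds

F1 | step 7 | (6S,7S,8S)-6,7-epoxide of 6 (erythro epoxy diol, vinyloxirane retained) | C=CC1(CO1)CC[C@@H]2O[C@@]2(C)[C@@H](O)C#CC(C)(O)CCC=C(C)C
F2 | step 7 | (6S,7R,8R)-8-senecioate of F1 after inversion (threo), 11-OH free | C=CC1(CO1)CC[C@@H]2O[C@@]2(C)[C@H](OC(=O)C=C(C)C)C#CC(C)(O)CCC=C(C)C
F3 | step 7 | (2E)-C17 enal from F2 | C/C=C(/C=O)CC[C@@H]1O[C@@]1(C)[C@H](OC(=O)C=C(C)C)C#CC(C)(O)CCC=C(C)C
F4 | step 7 | 17-O-trimethylsilyl dienol ether and 11-O-trimethylsilyl ether of F3 | C=CC(=CO[Si](C)(C)C)CC[C@@H]1O[C@@]1(C)[C@H](OC(=O)C=C(C)C)C#CC(C)(O[Si](C)(C)C)CCC=C(C)C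
F5 | step 7 | hexacarbonyldicobalt complex of F4 | C=CC(=CO[Si](C)(C)C)CC[C@@H]1O[C@@]1(C)[C@H](OC(=O)C=C(C)C)C23C4(C(C)(O[Si](C)(C)C)CCC=C(C)C)[Co]2(=C=O)(=C=O)(=C=O)[Co]34(=C=O)(=C=O)=C=O
F6 | step 7 | C11 propargylic cation of F5, triflate ion pair | C=CC(=CO[Si](C)(C)C)CC[C@@H]1O[C@@]1(C)[C@H](OC(=O)C=C(C)C)C23C4([C+](C)CCC=C(C)C)[Co]2(=C=O)(=C=O)(=C=O)[Co]34(=C=O)(=C=O)=C=O.[O-]S(=O)(=O)C(F)(F)F
F7 | step 7 | hexacarbonyldicobalt complex of the 9,10-didehydro analogue of 17 | CC(C)=CC(=O)O[C@@H]1C23C4([C@@](C)(CCC=C(C)C)C/C=C(/C=O)CC[C@@H]5O[C@]51C)[Co]2(=C=O)(=C=O)(=C=O)[Co]34(=C=O)(=C=O)=C=O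
F8 | step 11 | 8-O-chloromethanesulfonate of 15 | ClCS(=O)(=O)O[C@H]1/C=C\[C@@](C)(CCC=C(C)C)C/C=C(/C=O)CC[C@@H]2O[C@]21C
F9 | step 8 | 9,10-didehydro (cycloalkyne) analogue of 13 | CC(C)(C)[Si](C)(C)O[C@H]1C#C[C@@](C)(CCC=C(C)C)C/C=C(/C=O)CC/C=C1\C
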